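Everything rests on closing the pyran ring of the upper flavan unit last, through its O1–C2 bond. An intramolecular Mitsunobu etherification turns an open-chain (1R,3R)-1,3,3-triarylpropan-1-ol into the 2,4-trans chroman in one stereoinvertive 6-exo-tet operation. It exploits that C2 is a benzylic carbinol carbon five bonds away from the only free phenol oxygen (the A-ring O1 on C8a, ortho to C4a), while C4 already carries the C8-linked epigallocatechin unit. The precursor is built on benzylated (−)-epigallocatechin: C8 lithiation and addition to a salicylaldehyde, chiral-phosphoric-acid alkylation of the derived o-quinone methide with an aroylacetic acid (sets C4), then CBS reduction (sets the carbinol).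

Key step: step 8

Shorthand used in names: EGC(Bn6)-8-yl = (2R,3R)-3,5,7-tris(benzyloxy)-2-[3,4,5-tris(benzyloxy)phenyl]chroman-8-yl.

In step 6 the enantiomer of the phosphoric acid is chosen to give the 3R adduct.

Step 1
Reactants: 1 (−)-epigallocatechin
Product: 2 (2R,3R)-5,7-bis(benzyloxy)-2-[3,4,5-tris(benzyloxy)phenyl]chroman-3-ol
Conditions: BnBr (5.5 equiv), K2CO3, DMF, 0 °C → rt, argon
Reagents that add atoms: benzyl bromide, BrCc1ccccc1
Why: Williamson etherification in which carbonate deprotonates the five phenols but not the C3 alcohol, and the mild base under argon should spare the C2 centre and the pyrogallol ring; no stereocentre is formed.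

Step 2
Reactants: 2 (2R,3R)-5,7-bis(benzyloxy)-2-[3,4,5-tris(benzyloxy)phenyl]chroman-3-ol
Product: 3 (2R,3R)-5,7-bis(benzyloxy)-8-bromo-2-[3,4,5-tris(benzyloxy)phenyl]chroman-3-ol
Conditions: NBS (1.0 equiv), CH2Cl2, −78 → −20 °C, dark
Reagents that add atoms: N-bromosuccinimide, O=C1CCC(=O)N1Br
Why: Electrophilic aromatic bromination, which in 5,7-dialkoxyflavan-3-ols goes to C8 under kinetic control at low temperature, the crowded B ring being less activated; no stereocentre is formed.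

Step 3
Reactants: 3 (2R,3R)-5,7-bis(benzyloxy)-8-bromo-2-[3,4,5-tris(benzyloxy)phenyl]chroman-3-ol
Product: 4 (2R,3R)-3,5,7-tris(benzyloxy)-8-bromo-2-[3,4,5-tris(benzyloxy)phenyl]chromane
Conditions: NaH, BnBr, n-Bu4NI (cat.), THF/DMF, 0 °C → rt
Reagents that add atoms: benzyl bromide, BrCc1ccccc1
Why: Williamson etherification of the secondary alkoxide, which removes the last acidic proton before the organolithium step; the aryl bromide and the C2/C3 centres are inert to these conditions.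

Step 4
Reactants: 4 (2R,3R)-3,5,7-tris(benzyloxy)-8-bromo-2-[3,4,5-tris(benzyloxy)phenyl]chromane; 5 4-(benzyloxy)-2-hydroxybenzaldehyde
Product: 8 [4-(benzyloxy)-2-hydroxyphenyl][EGC(Bn6)-8-yl]methanol (both carbinol epimers), via aryllithium 6 (not isolated), via sodium phenolate 7 (not isolated)
Conditions: 4: t-BuLi (2.1 equiv), THF, −78 °C; 5: NaH (1.0 equiv), THF, 0 °C; combine at −78 → −30 °C; aq. NH4Cl; Et3N-washed silica
Reagents that add atoms: none
Why: Bromine–lithium exchange followed by 1,2-addition of the aryllithium to the aldehyde, whose phenol is masked beforehand as the phenolate so that it cannot quench the organolithium; the carbinol centre forms without control, which is harmless because step 6 planarises it.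

Step 5
Reactants: 9 1-[4-(benzyloxy)phenyl]ethan-1-one
Product: 11 3-[4-(benzyloxy)phenyl]-3-oxopropanoic acid, via lithium enolate 10 (not isolated)
Conditions: LDA (2.2 equiv), THF, −78 °C; CO2 (g); cold 1 M HCl; used at once
Reagents that add atoms: carbon dioxide, O=C=O
Why: Carboxylation of a ketone enolate with CO2, a standard entry to aroylacetic acids; the acid is kept cold and used at once because it decarboxylates on warming; no stereocentre is formed.

Step 6
Reactants: 8 [4-(benzyloxy)-2-hydroxyphenyl][EGC(Bn6)-8-yl]methanol; 11 3-[4-(benzyloxy)phenyl]-3-oxopropanoic acid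
Product: 14 (3R)-3-[4-(benzyloxy)-2-hydroxyphenyl]-1-[4-(benzyloxy)phenyl]-3-[EGC(Bn6)-8-yl]propan-1-one, via o-quinone methide 12 (not isolated), via keto acid adduct 13 (not isolated)
Conditions: the appropriate TRIP enantiomer (10 mol %), 11 (1.5 equiv), CHCl3, 0 °C → rt
Reagents that add atoms: none
Why: Brønsted-acid-catalysed o-quinone methide generation and decarboxylative conjugate alkylation, in which the chiral phosphoric acid dehydrates 8 to 12 and, hydrogen-bonded to its carbonyl oxygen and to the enol of 11, directs C–C bond formation to one face of the methide carbon (sets 3R) before 13 loses CO2.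

Step 7
Reactants: 14 (3R)-3-[4-(benzyloxy)-2-hydroxyphenyl]-1-[4-(benzyloxy)phenyl]-3-[EGC(Bn6)-8-yl]propan-1-one
Product: 15 (1R,3R)-3-[4-(benzyloxy)-2-hydroxyphenyl]-1-[4-(benzyloxy)phenyl]-3-[EGC(Bn6)-8-yl]propan-1-ol
Conditions: (S)-Me-CBS (0.3 equiv), BH3·SMe2 (2.5 equiv), THF, −20 °C; MeOH
Reagents that add atoms: none
Why: Corey–Bakshi–Shibata reduction in which the aryl group is the large and the CH2 chain the small substituent, so the (S)-oxazaborolidine should give the 1R carbinol under catalyst control, independent of the remote C3 centre, while the first equivalent of borane masks the phenol as a borate.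

Step 8
Reactants: 15 (1R,3R)-3-[4-(benzyloxy)-2-hydroxyphenyl]-1-[4-(benzyloxy)phenyl]-3-[EGC(Bn6)-8-yl]propan-1-ol
Product: 17 (2S,4R)-7-(benzyloxy)-2-[4-(benzyloxy)phenyl]-4-[EGC(Bn6)-8-yl]chromane, via alkoxyphosphonium phenoxide 16 (not isolated)
Conditions: PPh3, DIAD (slow addition), toluene/THF, 0 °C → rt, 0.01 M
Reagents that add atoms: none
Why: Mitsunobu cycloetherification: PPh3/DIAD convert the carbinol into the alkoxyphosphonium ion 16 while the betaine deprotonates the single free phenol, and the phenoxide displaces Ph3P=O intramolecularly. The closest known reaction type is the Mitsunobu closure of 1-aryl-3-(2-hydroxyaryl)propan-1-ols to flavans. The pyran ring closes through its O1–C2 bond in a 6-exo-tet SN2 mode. C2 is set by inversion of the CBS-derived 1R carbinol to 2S, and C4 (R) is not touched, so the 2,4-trans relationship follows from the two earlier reagent-controlled steps and not from ring conformational bias. The step needs SN2 displacement to outrun ionisation of the p-benzyloxybenzylic phosphonium ion (scrambling at C2, elimination to the styrene); the intramolecular six-membered closure, a non-polar solvent, low temperature and slow DIAD addition should secure this, and chemoselectivity follows because 15 holds only one free phenol and one free alcohol.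

Step 9
Reactants: 17 (2S,4R)-7-(benzyloxy)-2-[4-(benzyloxy)phenyl]-4-[EGC(Bn6)-8-yl]chromane
Product: 18 (2R,3R)-8-[(2S,4R)-7-hydroxy-2-(4-hydroxyphenyl)chroman-4-yl]-2-(3,4,5-trihydroxyphenyl)chromane-3,5,7-triol
Conditions: H2 (1 atm), 20% Pd(OH)2/C, THF/MeOH, rt; filtration and isolation under argon
Reagents that add atoms: none
Why: Hydrogenolysis of the eight benzyl ethers under mild conditions, which in benzylated flavan-3-ol and proanthocyanidin chemistry leaves the cyclic benzylic C2–O1 bonds and all four stereocentres intact.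

Compound list
1 | (−)-epigallocatechin | Oc1cc(O)c2c(c1)O[C@H](c1cc(O)c(O)c(O)c1)[C@H](O)C2 | starting material
2 | (2R,3R)-5,7-bis(benzyloxy)-2-[3,4,5-tris(benzyloxy)phenyl]chroman-3-ol | c1c(OCc2ccccc2)cc(OCc2ccccc2)c2c1O[C@H](c1cc(OCc3ccccc3)c(OCc3ccccc3)c(OCc3ccccc3)c1)[C@H](O)C2 | intermediate
3 | (2R,3R)-5,7-bis(benzyloxy)-8-bromo-2-[3,4,5-tris(benzyloxy)phenyl]chroman-3-ol | Brc1c(OCc2ccccc2)cc(OCc2ccccc2)c2c1O[C@H](c1cc(OCc3ccccc3)c(OCc3ccccc3)c(OCc3ccccc3)c1)[C@H](O)C2 | intermediate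
4 | (2R,3R)-3,5,7-tris(benzyloxy)-8-bromo-2-[3,4,5-tris(benzyloxy)phenyl]chromane | Brc1c(OCc2ccccc2)cc(OCc2ccccc2)c2c1O[C@H](c1cc(OCc3ccccc3)c(OCc3ccccc3)c(OCc3ccccc3)c1)[C@H](OCc1ccccc1)C2 | intermediate
5 | 4-(benzyloxy)-2-hydroxybenzaldehyde | O=Cc1ccc(OCc2ccccc2)cc1O | starting material
6 | [EGC(Bn6)-8-yl]lithium (formed in situ) | [Li]c1c(OCc2ccccc2)cc(OCc2ccccc2)c2c1O[C@H](c1cc(OCc3ccccc3)c(OCc3ccccc3)c(OCc3ccccc3)c1)[C@H](OCc1ccccc1)C2 | intermediate
7 | sodium 5-(benzyloxy)-2-formylphenolate (formed in situ) | O=Cc1ccc(OCc2ccccc2)cc1[O-].[Na+] | intermediate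
8 | [4-(benzyloxy)-2-hydroxyphenyl][EGC(Bn6)-8-yl]methanol (carbinol centre undefined, both epimers) | OC(c1ccc(OCc2ccccc2)cc1O)c1c(OCc2ccccc2)cc(OCc2ccccc2)c2c1O[C@H](c1cc(OCc3ccccc3)c(OCc3ccccc3)c(OCc3ccccc3)c1)[C@H](OCc1ccccc1)C2 | intermediate
9 | 1-[4-(benzyloxy)phenyl]ethan-1-one | CC(=O)c1ccc(OCc2ccccc2)cc1 | starting material
10 | lithium 1-[4-(benzyloxy)phenyl]ethen-1-olate (formed in situ) | C=C([O-])c1ccc(OCc2ccccc2)cc1.[Li+] | intermediate
11 | 3-[4-(benzyloxy)phenyl]-3-oxopropanoic acid | OC(=O)CC(=O)c1ccc(OCc2ccccc2)cc1 | intermediate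
12 | 3-(benzyloxy)-6-{[EGC(Bn6)-8-yl]methylidene}cyclohexa-2,4-dien-1-one (o-quinone methide, formed in situ, methide geometry not fixed) | O=C1C=C(OCc2ccccc2)C=CC1=Cc1c(OCc2ccccc2)cc(OCc2ccccc2)c2c1O[C@H](c1cc(OCc3ccccc3)c(OCc3ccccc3)c(OCc3ccccc3)c1)[C@H](OCc1ccccc1)C2 | intermediate
13 | 2-{(R)-[4-(benzyloxy)-2-hydroxyphenyl][EGC(Bn6)-8-yl]methyl}-3-[4-(benzyloxy)phenyl]-3-oxopropanoic acid (formed in situ, C2 of the acid undefined) | OC(=O)C(C(=O)c1ccc(OCc2ccccc2)cc1)[C@@H](c1c(OCc2ccccc2)cc(OCc2ccccc2)c2c1O[C@H](c1cc(OCc3ccccc3)c(OCc3ccccc3)c(OCc3ccccc3)c1)[C@H](OCc1ccccc1)C2)c1ccc(OCc2ccccc2)cc1O | intermediate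
14 | (3R)-3-[4-(benzyloxy)-2-hydroxyphenyl]-1-[4-(benzyloxy)phenyl]-3-[EGC(Bn6)-8-yl]propan-1-one | O=C(C[C@@H](c1c(OCc2ccccc2)cc(OCc2ccccc2)c2c1O[C@H](c1cc(OCc3ccccc3)c(OCc3ccccc3)c(OCc3ccccc3)c1)[C@H](OCc1ccccc1)C2)c1ccc(OCc2ccccc2)cc1O)c1ccc(OCc2ccccc2)cc1 | intermediate
15 | (1R,3R)-3-[4-(benzyloxy)-2-hydroxyphenyl]-1-[4-(benzyloxy)phenyl]-3-[EGC(Bn6)-8-yl]propan-1-ol | O[C@@H](c1ccc(OCc2ccccc2)cc1)C[C@@H](c1c(OCc2ccccc2)cc(OCc2ccccc2)c2c1O[C@H](c1cc(OCc3ccccc3)c(OCc3ccccc3)c(OCc3ccccc3)c1)[C@H](OCc1ccccc1)C2)c1ccc(OCc2ccccc2)cc1O | intermediate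
16 | alkoxytriphenylphosphonium phenoxide of 15 (zwitterion, formed in situ) | c1ccccc1[P+](c1ccccc1)(c1ccccc1)O[C@@H](c1ccc(OCc2ccccc2)cc1)C[C@@H](c1c(OCc2ccccc2)cc(OCc2ccccc2)c2c1O[C@H](c1cc(OCc3ccccc3)c(OCc3ccccc3)c(OCc3ccccc3)c1)[C@H](OCc1ccccc1)C2)c1ccc(OCc2ccccc2)cc1[O-] | intermediate
17 | (2S,4R)-7-(benzyloxy)-2-[4-(benzyloxy)phenyl]-4-[EGC(Bn6)-8-yl]chromane | O(Cc5ccccc5)c1ccc([C@@H]2C[C@@H](c3c(OCc5ccccc5)cc(OCc5ccccc5)c4c3O[C@H](c3cc(OCc5ccccc5)c(OCc5ccccc5)c(OCc5ccccc5)c3)[C@H](OCc5ccccc5)C4)c3ccc(OCc5ccccc5)cc3O2)cc1 | intermediate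
18 | (2R,3R)-8-[(2S,4R)-7-hydroxy-2-(4-hydroxyphenyl)chroman-4-yl]-2-(3,4,5-trihydroxyphenyl)chromane-3,5,7-triol | Oc1ccc([C@@H]2C[C@@H](c3c(O)cc(O)c4c3O[C@H](c3cc(O)c(O)c(O)c3)[C@H](O)C4)c3ccc(O)cc3O2)cc1 | target

Total step count: 9. Longest linear sequence: 8 steps (steps 1–4 and 6–9 from (−)-epigallocatechin); step 5 is a one-step side branch.

Steps most likely to fail

Step 6. What may go wrong: poor facial selectivity at the methide carbon, because the twisted, doubly ortho-oxygenated aryl group may weaken catalyst control. An uncatalysed background addition, Friedel–Crafts self-condensation through the free C6 position of the epigallocatechin A ring, and acid-induced cyclodehydration of the keto phenol are further risks. Fallback: catalyst control at this centre is given up in favour of separation after ring closure. Setting out from 8, alkylation with 11 under an achiral acid (diphenyl phosphate, CHCl3) would give 14 together with its epimer, the (3S)-ketone F1. The mixture is taken through the CBS reduction, which gives 15 and the (1R,3S)-diol F2, and then through the Mitsunobu closure. There the C4 epimers become the 2,4-trans flavan 17 and the 2,4-cis flavan F3, which differ in shape and polarity and are separated by chromatography. The route is rejoined at 17.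

Step 8. What may go wrong: ionisation of the p-benzyloxybenzylic oxyphosphonium ion ahead of displacement, which would erode the configuration at C2 and open an elimination path to the styrene. Fallback: the ring is closed through the aryl C8a–O bond instead, with retention at the carbinol. Setting out from 14, the phenol is converted into the aryl triflate F4 (Tf2O, pyridine, CH2Cl2, 0 °C). The ketone is then reduced with the (R)-oxazaborolidine and borane to the (1S,3R)-alcohol F5. Palladium-catalysed intramolecular C–O coupling (Pd(OAc)2, a bulky di-tert-butylbiarylphosphine such as RockPhos, Cs2CO3, toluene, 80 °C) closes the ring without any benzylic cation. The route is rejoined at 17.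

Step 4. What may go wrong: quenching of the hindered aryllithium by proton transfer (benzylic positions of the benzyl ethers), slow addition to the deactivated phenolate aldehyde, and loss of the acid-labile carbinol on isolation. Fallback: the polarity of the coupling is reversed. Setting out from 4, bromine–lithium exchange and trapping with DMF give the 8-carbaldehyde F6. The small O,C-dilithio reagent lithium 5-(benzyloxy)-2-lithiophenolate F7, made from commercial 5-(benzyloxy)-2-bromophenol with n-BuLi (2 equiv, THF, −78 °C), is then added in excess to F6. The route is rejoined at 8.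

Further compounds
F1 | step 6 | (3S)-3-[4-(benzyloxy)-2-hydroxyphenyl]-1-[4-(benzyloxy)phenyl]-3-[EGC(Bn6)-8-yl]propan-1-one | O=C(C[C@H](c1c(OCc2ccccc2)cc(OCc2ccccc2)c2c1O[C@H](c1cc(OCc3ccccc3)c(OCc3ccccc3)c(OCc3ccccc3)c1)[C@H](OCc1ccccc1)C2)c1ccc(OCc2ccccc2)cc1O)c1ccc(OCc2ccccc2)cc1
F2 | step 6 | (1R,3S)-3-[4-(benzyloxy)-2-hydroxyphenyl]-1-[4-(benzyloxy)phenyl]-3-[EGC(Bn6)-8-yl]propan-1-ol | O[C@@H](c1ccc(OCc2ccccc2)cc1)C[C@H](c1c(OCc2ccccc2)cc(OCc2ccccc2)c2c1O[C@H](c1cc(OCc3ccccc3)c(OCc3ccccc3)c(OCc3ccccc3)c1)[C@H](OCc1ccccc1)C2)c1ccc(OCc2ccccc2)cc1O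
F3 | step 6 | (2S,4S)-7-(benzyloxy)-2-[4-(benzyloxy)phenyl]-4-[EGC(Bn6)-8-yl]chromane | O(Cc5ccccc5)c1ccc([C@@H]2C[C@H](c3c(OCc5ccccc5)cc(OCc5ccccc5)c4c3O[C@H](c3cc(OCc5ccccc5)c(OCc5ccccc5)c(OCc5ccccc5)c3)[C@H](OCc5ccccc5)C4)c3ccc(OCc5ccccc5)cc3O2)cc1
F4 | step 8 | 5-(benzyloxy)-2-{(1R)-3-[4-(benzyloxy)phenyl]-3-oxo-1-[EGC(Bn6)-8-yl]propyl}phenyl trifluoromethanesulfonate | O=C(C[C@@H](c1c(OCc2ccccc2)cc(OCc2ccccc2)c2c1O[C@H](c1cc(OCc3ccccc3)c(OCc3ccccc3)c(OCc3ccccc3)c1)[C@H](OCc1ccccc1)C2)c1ccc(OCc2ccccc2)cc1OS(=O)(=O)C(F)(F)F)c1ccc(OCc2ccccc2)cc1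
F5 | step 8 | 5-(benzyloxy)-2-{(1R,3S)-3-[4-(benzyloxy)phenyl]-3-hydroxy-1-[EGC(Bn6)-8-yl]propyl}phenyl trifluoromethanesulfonate | O[C@H](c1ccc(OCc2ccccc2)cc1)C[C@@H](c1c(OCc2ccccc2)cc(OCc2ccccc2)c2c1O[C@H](c1cc(OCc3ccccc3)c(OCc3ccccc3)c(OCc3ccccc3)c1)[C@H](OCc1ccccc1)C2)c1ccc(OCc2ccccc2)cc1OS(=O)(=O)C(F)(F)F
F6 | step 4 | (2R,3R)-3,5,7-tris(benzyloxy)-2-[3,4,5-tris(benzyloxy)phenyl]chromane-8-carbaldehyde | O=Cc1c(OCc2ccccc2)cc(OCc2ccccc2)c2c1O[C@H](c1cc(OCc3ccccc3)c(OCc3ccccc3)c(OCc3ccccc3)c1)[C@H](OCc1ccccc1)C2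
F7 | step 4 | lithium 5-(benzyloxy)-2-lithiophenolate | [Li]Oc1cc(OCc2ccccc2)ccc1[Li]
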